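Equivalents mislead at this fork. Alpha and the flask both carry 0.800 equiv of second nucleophile, yet the flask holds twice the [second nucleophile] of alpha.

common to all: gas 2.5 mM (held)
- theta: starting material 36 mM; second nucleophile 0.40 equiv; run made earlier
- gamma: starting material 36 mM; second nucleophile 1.6 equiv; run made earlier
- alpha: starting material 18 mM; second nucleophile 0.80 equiv; run made earlier
- flask: starting material 36 mM; second nucleophile 0.800 equiv; time 2.0 min

| run | time / min | other capture product / % | target / % |
|---|---|---|---|
| theta | 0.200 | 3.5 | 2.8 |
| theta | 0.667 | 8.2 | 6.4 |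
| theta | 1.00 | 9.8 | 7.6 |
| theta | 1.50 | 10.2 | 8.3 |
| theta | 2.50 | 12.6 | 9.1 |
| gamma | 0.500 | 15.4 | 3.2 |
| gamma | 1.00 | 26.5 | 6.4 |
| gamma | 1.33 | 29.4 | 6.6 |
| gamma | 2.00 | 35.5 | 6.1 |
| gamma | 2.50 | 36.6 | 5.5 |
| alpha | 0.500 | 7.0 | 6.3 |
| alpha | 1.00 | 10.0 | 5.8 |
| alpha | 1.33 | 10.1 | 7.5 |
| alpha | 2.00 | 12.4 | 7.8 |
| alpha | 2.50 | 12.9 | 7.9 |

(each reading ± 1 percentage point)

* ratio of other capture product to target at 5.0 s
* ratio of other capture product to target at 20 s
* ratio of other capture product to target at 2.0 min

Follow one molecule of intermediate. It can meet first nucleophile and become target, or meet second nucleophile and become other capture product. The odds between these two scale with [second nucleophile] over [first nucleophile], and the gas has the same saturation concentration, 2.5 mM, in theta, gamma and alpha. So we carry one number: the ratio of other capture product to target at 2.0 min, per mM of second nucleophile charged, a selectivity factor taken at a fixed sampling time. We call it s.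

Gamma holds 57.6 mM and reads 35.5% against 6.1% at 2.00 min, so s is 0.101 mM⁻¹. The scatter of 1 percentage point weighs heavily on so small a target reading. Alpha offers a check from another run: s predicts 1.45 there, and alpha reads 1.59.

For the flask, with 28.8 mM, we reckon 2.91 at 2.0 min. That is above alpha's reading and below gamma's, and no earlier run held this concentration. So we run the flask as charged, to read the ratio at this concentration. That is no judgement on the charge, since no limit on the ratio has been set. We commit to no earlier time, since s was read at 2.0 min.

The forecast gives 3, 2.5 and 2.9, holding that “The capture ratio depends on the absolute second-nucleophile concentration, not on equivalents.”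

The flask gives 1.91, 1.90 and 2.87.

    starting material → intermediate (k = 0.0170 s⁻¹)
    first nucleophile + intermediate → target (k = 280 M⁻¹ s⁻¹)
    second nucleophile + intermediate → other capture product (k = 28.0 M⁻¹ s⁻¹)
    intermediate → solvolysis product (k = 1.50 s⁻¹)
    gas ⇌ first nucleophile, rate k5*(csat - [first nucleophile]) (kL = 0.570 s⁻¹)
    target → over-reaction product (k = 1.20 × 10⁻⁵ s⁻¹)
    target ⇌ isomer of the product (K = 1.90, k = 0.0500 s⁻¹)

The forecast stands high at the two early times and agrees at 2.0 min, as does s. At that time the flask holds 12.3% isomer of the product beside 7.40% target. A neighbour charged with 3.20 equiv holds 115.2 mM, so s gives 11.6. That neighbour gives 12.0, with 50.3% other capture product and 4.20% target.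

The readings were generated by integration for substances that don't exist; noise was put on by code.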